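Locants: the upper flavan is rings A/C/B with C2–C4. The lower flavan is rings D/F/E with primed locants (O1', C2'–C4', C4a', C5'–C8a'). The target is guibourtinidol-(4α→6')-ent-epifisetinidol.
Cuts, in retrosynthetic order: the six O-benzyl groups, C4'–C4a' (ring F), O1'–C2' (aryl ether), C3–O and C4–H across a C3=C4 alkene, and C4–C6' (interflavan bond).
Enabling feature: in ring F the methylene C4' sits on C4a' of the resorcinol-type ring D, ortho to O1' and para to O7'. It is followed by the carbinol C3' and the O1'-bearing benzylic C2', so ring F is what forms when that arene carbon opens the CH2 end of a 1-aryl-2,3-epoxypropyl aryl ether.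
Forward order: rings A, B and C arrive with (S)-liquiritigenin, and ring D is added to C4 as an arylcerium reagent. Dehydration and hydroboration complete the upper unit, ring E with C2'–C4' is attached to O1', ring F closes last, and hydrogenolysis follows.
Stereochemistry: C2 comes from the chiral pool, and C3 and C4 from syn hydroboration anti to ring B. C3' comes from a Sharpless kinetic resolution with D-(−)-DIPT, and C2' from SN2 inversion of the resolved carbinol in the Mitsunobu etherification.

Key step: step 11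

Assumption: commercial (S)-liquiritigenin is taken as a single enantiomer, to be confirmed by chiral HPLC after the first step. C2 keeps its geometry throughout, and its descriptor changes from S to R only because C3 gains oxygen.

Step 1
Reactants: 1 (S)-liquiritigenin
Product: 2 (2S)-7-benzyloxy-2-(4-benzyloxyphenyl)chroman-4-one
Conditions: BnOH (2.5 equiv), PPh3, DIAD, THF, 0 °C to rt
Reagents that add atoms: benzyl alcohol, OCc1ccccc1
Why: Mitsunobu O-alkylation of both phenols needs no added base, so C3 is not deprotonated, the retro-oxa-Michael opening to the chalcone that racemises flavanones under carbonate conditions is avoided, and C2 stays untouched.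

Step 2
Reactants: 3 4-bromoresorcinol
Product: 4 2-bromo-5-(triisopropylsilyloxy)phenol
Conditions: TIPSCl (1.0 equiv), imidazole, CH2Cl2/DMF, 0 °C
Reagents that add atoms: triisopropylsilyl chloride, CC(C)[Si](Cl)(C(C)C)C(C)C
Why: In this sterically governed monosilylation the bulky chlorosilane should react at the hydroxyl para to bromine rather than at the one flanked by bromine.

Step 3
Reactants: 4 2-bromo-5-(triisopropylsilyloxy)phenol
Product: 5 2-benzyloxy-1-bromo-4-(triisopropylsilyloxy)benzene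
Conditions: BnBr, K2CO3, acetone, 40 °C
Reagents that add atoms: benzyl bromide, BrCc1ccccc1
Why: Williamson etherification of the remaining, more acidic ortho-bromophenol should be clean, because the hindered aryl TIPS ether tolerates carbonate in acetone.

Step 4
Reactants: 5 2-benzyloxy-1-bromo-4-(triisopropylsilyloxy)benzene; 2 (2S)-7-benzyloxy-2-(4-benzyloxyphenyl)chroman-4-one
Product: 9 (2S)-7-benzyloxy-2-(4-benzyloxyphenyl)-4-[2-benzyloxy-4-(triisopropylsilyloxy)phenyl]-2H-chromene, via aryllithium 6 (not isolated), via arylcerium dichloride 7 (not isolated), via tertiary C4 carbinol 8 (not isolated)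
Conditions: 5 (1.4 equiv), n-BuLi, THF, −78 °C; anhydrous CeCl3, −78 °C; 2, −78 to −20 °C; aq NH4Cl; crude 8, PPTS (10 mol %), 4 Å MS, CH2Cl2, rt
Reagents that add atoms: none
Why: In this organocerium 1,2-addition followed by E1 dehydration, the weakly basic aryl–CeCl2 reagent should add to the C4 carbonyl faster than it enolises C3, and the doubly benzylic carbinol, whose cation is stabilised by four oxygen donors, loses water under buffered acid towards C3, the only β-CH, without touching C2.

Step 5
Reactants: 9 (2S)-7-benzyloxy-2-(4-benzyloxyphenyl)-4-[2-benzyloxy-4-(triisopropylsilyloxy)phenyl]-2H-chromene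
Product: 11 (2R,3S)-2,3-trans-3,4-trans-7-benzyloxy-2-(4-benzyloxyphenyl)-4-[2-benzyloxy-4-(triisopropylsilyloxy)phenyl]chroman-3-ol, via C3 alkylborane 10 (not isolated)
Conditions: BH3·THF (3 equiv), THF, 0 °C to rt; then 30% H2O2, aq NaOAc, 0 °C to rt
Reagents that add atoms: hydrogen peroxide, OO
Why: In this hydroboration–oxidation, a reaction type known for flav-3-enes, boron goes to the non-benzylic C3 and hydrogen to C4 in a syn addition on the face opposite ring B, and C–B oxidation with retention then places the C3 oxygen trans to ring B and ring D trans to that oxygen, while the acetate buffer spares the aryl silyl ether.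

Step 6
Reactants: 11 (2R,3S)-2,3-trans-3,4-trans-7-benzyloxy-2-(4-benzyloxyphenyl)-4-[2-benzyloxy-4-(triisopropylsilyloxy)phenyl]chroman-3-ol
Product: 12 (2R,3S)-2,3-trans-3,4-trans-3,7-bis(benzyloxy)-2-(4-benzyloxyphenyl)-4-[2-benzyloxy-4-(triisopropylsilyloxy)phenyl]chroman
Conditions: NaH, BnBr, n-Bu4NI (cat.), THF, 0 °C to rt
Reagents that add atoms: benzyl bromide, BrCc1ccccc1
Why: This Williamson benzylation of the secondary C3 alkoxide is standard for O-benzylated flavan-3-ols, and it is run in THF rather than DMF so that the aryl TIPS ether is not stripped.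

Step 7
Reactants: 12 (2R,3S)-2,3-trans-3,4-trans-3,7-bis(benzyloxy)-2-(4-benzyloxyphenyl)-4-[2-benzyloxy-4-(triisopropylsilyloxy)phenyl]chroman
Product: 13 3-benzyloxy-4-[(2R,3S)-2,3-trans-3,4-trans-3,7-bis(benzyloxy)-2-(4-benzyloxyphenyl)chroman-4-yl]phenol
Conditions: TBAF, AcOH (1:1), THF, 0 °C
Reagents that add atoms: none
Why: Buffered fluoride desilylation frees only the ring D hydroxyl that becomes O1', because the benzyl ethers and the three stereocentres are inert to fluoride.

Step 8
Reactants: 14 3,4-bis(benzyloxy)benzaldehyde; 15 vinylmagnesium bromide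
Product: 16 rac-1-[3,4-bis(benzyloxy)phenyl]prop-2-en-1-ol
Conditions: THF, 0 °C; aq NH4Cl
Reagents that add atoms: none
Why: Grignard 1,2-addition to a non-enolisable aldehyde should be clean, and the carbinol is made racemic on purpose because the next step resolves it.

Step 9
Reactants: 16 rac-1-[3,4-bis(benzyloxy)phenyl]prop-2-en-1-ol
Product: 17 (R)-[3,4-bis(benzyloxy)phenyl][(2S)-oxiran-2-yl]methanol (erythro)
Conditions: Ti(OiPr)4 (0.15 equiv), D-(−)-DIPT (0.2 equiv), t-BuOOH (0.45 equiv), 4 Å MS, CH2Cl2, −20 °C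
Reagents that add atoms: tert-butyl hydroperoxide, CC(C)(C)OO
Why: In this Sharpless kinetic resolution the D-(−)-tartrate catalyst should epoxidise the (S)-allylic alcohol much faster than its antipode and deliver oxygen to the alkene face that gives the erythro epoxy alcohol, so stopping below half conversion fixes the (2S)-oxirane carbon and selects the carbinol that is named R once the oxirane outranks the aryl group.

Step 10
Reactants: 13 3-benzyloxy-4-[(2R,3S)-2,3-trans-3,4-trans-3,7-bis(benzyloxy)-2-(4-benzyloxyphenyl)chroman-4-yl]phenol; 17 (R)-[3,4-bis(benzyloxy)phenyl][(2S)-oxiran-2-yl]methanol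
Product: 18 (2R,3S)-2,3-trans-3,4-trans-3,7-bis(benzyloxy)-2-(4-benzyloxyphenyl)-4-{2-benzyloxy-4-[(S)-[3,4-bis(benzyloxy)phenyl][(2S)-oxiran-2-yl]methoxy]phenyl}chroman (threo ether)
Conditions: 17 (1.3 equiv), PPh3, DIAD, toluene, 0 °C to rt
Reagents that add atoms: none
Why: In this Mitsunobu etherification, known for phenols with 1-aryl-2,3-epoxypropan-1-ols, the phenoxide should displace the phosphonium-activated carbinol by SN2 with inversion (R to S at C2'), helped by the non-polar solvent and the electron-withdrawing oxirane, and any ether from the minor enantiomer of 17 is now a separable diastereomer.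

Step 11
Reactants: 18 (2R,3S)-2,3-trans-3,4-trans-3,7-bis(benzyloxy)-2-(4-benzyloxyphenyl)-4-{2-benzyloxy-4-[(S)-[3,4-bis(benzyloxy)phenyl][(2S)-oxiran-2-yl]methoxy]phenyl}chroman
Product: 19 hexa-O-benzyl-guibourtinidol-(4α→6')-ent-epifisetinidol with free C3'-OH and a (2'S,3'S)-2,3-cis lower unit
Conditions: AuCl3 (5 mol %), AgOTf (15 mol %), tetramethylthiourea (5 mol %), 4 Å MS, ClCH2CH2Cl, rt
Reagents that add atoms: none
Why: Cationic trivalent gold formed from AuCl3 and AgOTf coordinates the oxirane oxygen, C4a' of ring D attacks the CH2 terminus (C4') from the rear in an SN2-like Friedel–Crafts alkylation, and rearomatisation with proton transfer to the C3' alkoxide releases 19 and the catalyst. The closest known reaction type is the gold-catalysed cycloalkylation of aryl glycidyl ethers and of 1-aryl-2,3-epoxypropyl aryl ethers to chroman-3-ols and O-benzylated flavan-3-ols. Ring F closes in the 6-endo mode, with both oxirane carbons ending up in the ring, whereas the 5-exo alternative would need attack at the secondary C3', which is shielded by the branched C2' and inductively deactivated by O1'. No stereocentre is created because C4' is a methylene, and since C3' keeps its C–O bond and C2' is a spectator, the (S,S)-threo ether maps onto the (2'S,3'S)-2,3-cis flavan-3-ol. The step needs site selectivity between the two positions ortho to O1': C4a' is para to the O7' benzyl ether and has only C5'–H as neighbour, whereas C8' is wedged between the two alkoxy groups. It also needs chemoselectivity over ionisation of the benzylic C2'–O1' bond, which the low catalyst loading, the thiourea ligand, the molecular sieves and room temperature are meant to secure.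

Step 12
Reactants: 19 hexa-O-benzyl-guibourtinidol-(4α→6')-ent-epifisetinidol
Product: 20 guibourtinidol-(4α→6')-ent-epifisetinidol (upper unit 2R,3S, 2,3-trans-3,4-trans; lower unit 2'S,3'S, 2,3-cis)
Conditions: H2 (1 atm), Pd(OH)2/C, THF/MeOH 1:1, rt
Reagents that add atoms: none
Why: Catalytic hydrogenolysis should remove all six benzyl ethers under neutral conditions that are established for O-benzylated flavan-3-ols and their dimers and that leave the ring C–O bonds and all five stereocentres intact.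

Compound list
1 | (S)-liquiritigenin, (2S)-7-hydroxy-2-(4-hydroxyphenyl)chroman-4-one | Oc1ccc([C@H]2Oc3cc(O)ccc3C(=O)C2)cc1 | starting material
2 | (2S)-7-benzyloxy-2-(4-benzyloxyphenyl)chroman-4-one | c1ccccc1COc1ccc([C@H]2Oc3cc(OCc4ccccc4)ccc3C(=O)C2)cc1 | intermediate
3 | 4-bromoresorcinol | Oc1ccc(Br)c(O)c1 | starting material
4 | 2-bromo-5-(triisopropylsilyloxy)phenol | Oc1cc(O[Si](C(C)C)(C(C)C)C(C)C)ccc1Br | intermediate
5 | 2-benzyloxy-1-bromo-4-(triisopropylsilyloxy)benzene | Brc1ccc(O[Si](C(C)C)(C(C)C)C(C)C)cc1OCc1ccccc1 | intermediate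
6 | 2-benzyloxy-4-(triisopropylsilyloxy)phenyllithium (not isolated) | [Li]c1ccc(O[Si](C(C)C)(C(C)C)C(C)C)cc1OCc1ccccc1 | intermediate
7 | [2-benzyloxy-4-(triisopropylsilyloxy)phenyl]cerium dichloride (not isolated) | Cl[Ce](Cl)c1ccc(O[Si](C(C)C)(C(C)C)C(C)C)cc1OCc1ccccc1 | intermediate
8 | (2S)-7-benzyloxy-2-(4-benzyloxyphenyl)-4-[2-benzyloxy-4-(triisopropylsilyloxy)phenyl]chroman-4-ol, C4 epimers (not isolated) | c1ccccc1COc1ccc([C@H]2Oc3cc(OCc4ccccc4)ccc3C(O)(c3ccc(O[Si](C(C)C)(C(C)C)C(C)C)cc3OCc3ccccc3)C2)cc1 | intermediate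
9 | (2S)-7-benzyloxy-2-(4-benzyloxyphenyl)-4-[2-benzyloxy-4-(triisopropylsilyloxy)phenyl]-2H-chromene | c1ccccc1COc1ccc([C@H]2Oc3cc(OCc4ccccc4)ccc3C(c3ccc(O[Si](C(C)C)(C(C)C)C(C)C)cc3OCc3ccccc3)=C2)cc1 | intermediate
10 | C3 alkylborane, boron trans to ring B and trans to ring D (not isolated) | c1ccccc1COc1ccc([C@H]2Oc3cc(OCc4ccccc4)ccc3[C@@H](c3ccc(O[Si](C(C)C)(C(C)C)C(C)C)cc3OCc3ccccc3)[C@@H]2B)cc1 | intermediate
11 | (2R,3S)-2,3-trans-3,4-trans-7-benzyloxy-2-(4-benzyloxyphenyl)-4-[2-benzyloxy-4-(triisopropylsilyloxy)phenyl]chroman-3-ol | c1ccccc1COc1ccc([C@H]2Oc3cc(OCc4ccccc4)ccc3[C@@H](c3ccc(O[Si](C(C)C)(C(C)C)C(C)C)cc3OCc3ccccc3)[C@@H]2O)cc1 | intermediate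
12 | (2R,3S)-2,3-trans-3,4-trans-3,7-bis(benzyloxy)-2-(4-benzyloxyphenyl)-4-[2-benzyloxy-4-(triisopropylsilyloxy)phenyl]chroman | c1ccccc1COc1ccc([C@H]2Oc3cc(OCc4ccccc4)ccc3[C@@H](c3ccc(O[Si](C(C)C)(C(C)C)C(C)C)cc3OCc3ccccc3)[C@@H]2OCc2ccccc2)cc1 | intermediate
13 | 3-benzyloxy-4-[(2R,3S)-2,3-trans-3,4-trans-3,7-bis(benzyloxy)-2-(4-benzyloxyphenyl)chroman-4-yl]phenol | c1ccccc1COc1ccc([C@H]2Oc3cc(OCc4ccccc4)ccc3[C@@H](c3ccc(O)cc3OCc3ccccc3)[C@@H]2OCc2ccccc2)cc1 | intermediate
14 | 3,4-bis(benzyloxy)benzaldehyde | O=Cc1ccc(OCc2ccccc2)c(OCc2ccccc2)c1 | starting material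
15 | vinylmagnesium bromide | C=C[Mg]Br | starting material
16 | rac-1-[3,4-bis(benzyloxy)phenyl]prop-2-en-1-ol | OC(C=C)c1ccc(OCc2ccccc2)c(OCc2ccccc2)c1 | intermediate
17 | (R)-[3,4-bis(benzyloxy)phenyl][(2S)-oxiran-2-yl]methanol (erythro) | O[C@H](c1ccc(OCc2ccccc2)c(OCc2ccccc2)c1)[C@@H]1CO1 | intermediate
18 | threo epoxy ether: upper unit 13 bearing the (S)-[3,4-bis(benzyloxy)phenyl][(2S)-oxiran-2-yl]methyl group on O1' | c1ccccc1COc1ccc([C@H]2Oc3cc(OCc4ccccc4)ccc3[C@@H](c3ccc(O[C@@H](c4ccc(OCc5ccccc5)c(OCc5ccccc5)c4)[C@@H]4CO4)cc3OCc3ccccc3)[C@@H]2OCc2ccccc2)cc1 | intermediate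
19 | hexa-O-benzyl-guibourtinidol-(4α→6')-ent-epifisetinidol, free C3'-OH, lower unit (2'S,3'S)-cis | c1ccccc1COc1ccc([C@H]2Oc3cc(OCc4ccccc4)ccc3[C@@H](c3cc4c(cc3OCc3ccccc3)O[C@@H](c3ccc(OCc5ccccc5)c(OCc5ccccc5)c3)[C@@H](O)C4)[C@@H]2OCc2ccccc2)cc1 | intermediate
20 | guibourtinidol-(4α→6')-ent-epifisetinidol (CNP0243811.1) | Oc1ccc([C@H]2Oc3cc(O)ccc3[C@@H](c3cc4c(cc3O)O[C@@H](c3ccc(O)c(O)c3)[C@@H](O)C4)[C@@H]2O)cc1 | target

Total step count: 12.
Longest linear sequence: 9 steps (steps 2, 3, 4, 5, 6, 7, 10, 11 and 12, starting from 3).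

Steps most likely to fail

Step 11. The Lewis acid may ionise the electron-rich benzylic C2'–O1' bond, which would lose the lower fragment or epimerise C2'. The arene may also attack through C8', or the oxirane may rearrange by hydride shift. The fallback sets out from 13 and returns at 19. It replaces the electrophilic closure by an anionic one whose site is fixed by a halogen.
- NIS in MeCN should iodinate 13 at the open position ortho to the hydroxyl and para to the benzyloxy group, giving the iodophenol F1.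
- Mitsunobu coupling of F1 with 17 gives the iodo epoxide F2.
- Li2NiBr4 in THF opens the oxirane at its CH2 to the bromohydrin F3.
- Ethyl vinyl ether with PPTS masks the C3' hydroxyl as the 1-ethoxyethyl acetal F4.
- PhLi at −78 °C effects iodine–lithium exchange, and the metalated C4a' displaces the primary bromide (Parham-type cyclisation) to give the ring-closed acetal F5.
- Aqueous AcOH in THF removes the acetal to give 19.

Step 10. Partial SN1 leakage at the electron-rich benzylic carbinol would erode the inversion at C2', and the oxirane could be opened by the phenoxide. The fallback sets out from 16 and 13 and returns at 18. The enantiomer of 16 left over from step 9 can be used, since its stereocentre is erased. Both stereocentres are then set by two separate SN2 events.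
- Re2O7-catalysed 1,3-transposition of 16 gives the (E)-cinnamyl alcohol F6.
- Sharpless asymmetric epoxidation with D-(−)-DET gives the (2R,3R)-epoxy alcohol F7.
- The sodium phenoxide of 13 opens F7 at the benzylic carbon with inversion, giving the (2R,3S)-diol F8.
- 4-Nitrobenzoyl chloride in pyridine at low temperature acylates the primary hydroxyl to give the mono-ester F9.
- MsCl with Et3N gives the secondary mesylate F10.
- Aqueous NaOH in dioxane cleaves the ester, and the primary alkoxide displaces the mesylate with inversion at C3', giving 18.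

Step 4. The flavanone may be enolised and then lose the ring A phenoxide by β-elimination (chalcone formation), which consumes 2. Acid contact during the dehydration may erode C2. The fallback sets out from 2 and 5 and returns at 9, and it avoids both the carbonyl addition and the carbinol. Condensation of 2 with TsNHNH2 in MeOH gives the N-tosylhydrazone F11. Barluenga cross-coupling of F11 with bromide 5 (Pd2(dba)3, XPhos, LiOt-Bu, dioxane, 90 °C) should give 9 directly. The aryl group migrates onto the palladium carbene at C4, and β-hydride elimination then occurs towards C3. The enantiomeric purity of 9 is to be checked after this hot step.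

Further compounds
F1 | step 11 | 5-benzyloxy-2-iodo-4-[(2R,3S)-2,3-trans-3,4-trans-3,7-bis(benzyloxy)-2-(4-benzyloxyphenyl)chroman-4-yl]phenol | c1ccccc1COc1ccc([C@H]2Oc3cc(OCc4ccccc4)ccc3[C@@H](c3cc(I)c(O)cc3OCc3ccccc3)[C@@H]2OCc2ccccc2)cc1
F2 | step 11 | iodo epoxide, 18 with iodine at the future C4a' | c1ccccc1COc1ccc([C@H]2Oc3cc(OCc4ccccc4)ccc3[C@@H](c3cc(I)c(O[C@@H](c4ccc(OCc5ccccc5)c(OCc5ccccc5)c4)[C@@H]4CO4)cc3OCc3ccccc3)[C@@H]2OCc2ccccc2)cc1
F3 | step 11 | bromohydrin from F2, primary bromide at C4' and free C3'-OH | c1ccccc1COc1ccc([C@H]2Oc3cc(OCc4ccccc4)ccc3[C@@H](c3cc(I)c(O[C@@H](c4ccc(OCc5ccccc5)c(OCc5ccccc5)c4)[C@@H](O)CBr)cc3OCc3ccccc3)[C@@H]2OCc2ccccc2)cc1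
F4 | step 11 | 1-ethoxyethyl acetal of F3 (acetal carbon as a mixture) | c1ccccc1COc1ccc([C@H]2Oc3cc(OCc4ccccc4)ccc3[C@@H](c3cc(I)c(O[C@@H](c4ccc(OCc5ccccc5)c(OCc5ccccc5)c4)[C@@H](OC(C)OCC)CBr)cc3OCc3ccccc3)[C@@H]2OCc2ccccc2)cc1
F5 | step 11 | 3'-O-(1-ethoxyethyl) derivative of 19 (acetal carbon as a mixture) | c1ccccc1COc1ccc([C@H]2Oc3cc(OCc4ccccc4)ccc3[C@@H](c3cc4c(cc3OCc3ccccc3)O[C@@H](c3ccc(OCc5ccccc5)c(OCc5ccccc5)c3)[C@@H](OC(C)OCC)C4)[C@@H]2OCc2ccccc2)cc1
F6 | step 10 | (E)-3-[3,4-bis(benzyloxy)phenyl]prop-2-en-1-ol | OC/C=C/c1ccc(OCc2ccccc2)c(OCc2ccccc2)c1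
F7 | step 10 | [(2R,3R)-3-[3,4-bis(benzyloxy)phenyl]oxiran-2-yl]methanol | OC[C@H]1O[C@@H]1c1ccc(OCc2ccccc2)c(OCc2ccccc2)c1
F8 | step 10 | (2R,3S)-3-aryloxy-3-[3,4-bis(benzyloxy)phenyl]propane-1,2-diol, aryloxy = O1' of 13 | c1ccccc1COc1ccc([C@H]2Oc3cc(OCc4ccccc4)ccc3[C@@H](c3ccc(O[C@@H](c4ccc(OCc5ccccc5)c(OCc5ccccc5)c4)[C@H](O)CO)cc3OCc3ccccc3)[C@@H]2OCc2ccccc2)cc1
F9 | step 10 | primary 4-nitrobenzoate of F8 | c1ccccc1COc1ccc([C@H]2Oc3cc(OCc4ccccc4)ccc3[C@@H](c3ccc(O[C@@H](c4ccc(OCc5ccccc5)c(OCc5ccccc5)c4)[C@H](O)COC(=O)c4ccc(cc4)[N+](=O)[O-])cc3OCc3ccccc3)[C@@H]2OCc2ccccc2)cc1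
F10 | step 10 | secondary mesylate of F9 | c1ccccc1COc1ccc([C@H]2Oc3cc(OCc4ccccc4)ccc3[C@@H](c3ccc(O[C@@H](c4ccc(OCc5ccccc5)c(OCc5ccccc5)c4)[C@H](OS(C)(=O)=O)COC(=O)c4ccc(cc4)[N+](=O)[O-])cc3OCc3ccccc3)[C@@H]2OCc2ccccc2)cc1
F11 | step 4 | N-tosylhydrazone of 2 | c1ccccc1COc1ccc([C@H]2Oc3cc(OCc4ccccc4)ccc3C(=NNS(=O)(=O)c3ccc(C)cc3)C2)cc1
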